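The partner is the molecule I follow first, then the target it makes.

| flask | starting material | partner | protic impurity | temperature | remark | time |
|---|---|---|---|---|---|---|
| Monday's | 0.24 M | 0.48 M | 0.24 M | 95 °C | run made earlier |  |
| Sunday's | 0.24 M | 0.48 M | 0.34 M | 106 °C | run made earlier |  |
| Friday's | 0.24 M | 0.48 M | 0.53 M | 95 °C | run made earlier |  |
| Thursday's | 0.24 M | 0.72 M | 0.24 M | 106 °C | run made earlier |  |
| zeta | 0.24 M | 0.480 M (fed, over 3.0 min) | 0.240 M | 100 °C | all else is in the flask from the start; the feed brings no volume worth counting | 4.0 min |
| epsilon | 0.24 M (fed, over 3.0 min) | 0.480 M | 0.240 M |  | the addition at 80 °C, then warmed to 100 °C; the feed brings no volume worth counting | 4.0 min |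
| alpha | 0.24 M | 0.480 M | 0.240 M | 100 °C | everything together at the start | 4.0 min |
| theta | 0.24 M (fed, over 3.0 min) | 0.480 M | 0.240 M | 100 °C | all else is in the flask from the start; the feed brings no volume worth counting | 4.0 min |

| run | time / min | target / % |
|---|---|---|
| Monday's | 0.500 | 16.0 |
| Monday's | 1.00 | 14.4 |
| Monday's | 1.33 | 14.4 |
| Monday's | 2.00 | 12.8 |
| Monday's | 2.50 | 11.5 |
| Sunday's | 0.250 | 14.8 |
| Sunday's | 0.500 | 13.0 |
| Sunday's | 0.833 | 12.5 |
| Sunday's | 1.50 | 8.5 |
| Sunday's | 3.00 | 4.0 |
| Friday's | 0.250 | 13.1 |
| Friday's | 0.500 | 13.2 |
| Friday's | 0.833 | 12.6 |
| Friday's | 1.50 | 10.6 |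
| Friday's | 3.00 | 8.6 |
| Thursday's | 0.667 | 14.1 |
| Thursday's | 1.33 | 10.0 |
| Thursday's | 2.00 | 7.5 |
| Thursday's | 2.50 | 6.1 |
| Thursday's | 3.00 | 5.3 |

(standard deviation of a reading: 0.5 percentage points)

- for target the crystals are counted in
- as a solid, counted per litre of solution: crystals
- steps under discussion: 2 partner -> homo product; partner + protic impurity -> quenched reagent; target -> over-reaction product; starting material -> intermediate; crystals <-> target; partner + intermediate -> target

* which flask leads in amount of target, in percent of the starting material charged ("all alike" within 1.5 percentage points) (zeta / epsilon / alpha / theta / all alike)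
* how much target is there at the end, in percent of the starting material charged: zeta
* how much target is there at the end, in percent of the starting material charged: epsilon
* how much target is there at the end, in percent of the starting material charged: alpha
* how much target is there at the end, in percent of the starting material charged: theta

1. Fastest rung: the growth of target in batch. Sunday's run stands highest at its first reading, 14.8% at 0.250 min. Friday's run goes from 13.1% to 13.2%, no gain beyond scatter. So in both runs the readings show no growth after 0.500 min.

2. Middle rung: the feed, which lasts 3.0 min, longer than that. In theta, 0.167 of the starting material has entered by 0.500 min, so I expect little target there. In zeta (semi-batch in the partner), I expect the partner to reach intermediate throughout the feed.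

3. Slowest rung: loss of target. From first to last reading, Monday's run falls at 0.165 min⁻¹ and Sunday's at 0.476 min⁻¹. Friday's run, at Monday's temperature with more protic impurity, falls at 0.153 min⁻¹, so I put the difference between Monday's and Sunday's on temperature. Between them, at 100 °C, I read 0.267 min⁻¹. Its time, 3.75 min, is longer than the feed.

4. The rule: 0.344 is the keeping fraction, the share of target made at the start that is still target at 4.0 min and 100 °C.

5. My reckoning for alpha: Monday's first reading, run back to zero time, gives 0.174 of the charge made at 95 °C. I take the same share for alpha, and the keeping fraction leaves 0.0599. For zeta, if the whole charge couples evenly through the feed, target has a mean age of 2.50 min, and I estimate that 0.513 of the charge stands.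

6. The forecast names zeta: zeta 40% (20% to 60%), epsilon 1%, alpha 6%, theta 0.7%. Its ground for zeta: “feeding the partner keeps its concentration low, which suppresses second-order homocoupling”. My zeta figure stands above it.

7. The flasks give zeta in the lead: zeta 44.8%, epsilon 2.73%, alpha 6.30%, theta 0.749%.

    2 partner → homo product (k = 2.50 M⁻¹ s⁻¹, Ea = 72.0 kJ mol⁻¹)
    partner + protic impurity → quenched reagent (k = 0.330 M⁻¹ s⁻¹, Ea = 75.0 kJ mol⁻¹)
    target → over-reaction product (k = 0.00440 s⁻¹, Ea = 112 kJ mol⁻¹)
    starting material → intermediate (k = 0.0580 s⁻¹, Ea = 88.0 kJ mol⁻¹)
    crystals ⇌ target, rate k5*(cs5 - [target]) while solid is left; crystals form when [target] > cs5 (solubility = 0.210 M, k = 0.250 s⁻¹)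
    partner + intermediate → target (k = 6.40 M⁻¹ s⁻¹, Ea = 67.0 kJ mol⁻¹)
    (constants at 100 °C)

8. In theta, half the turnover up to the asked time is done by 0.346 s for the homo product step, but by 1.78 min for the step to intermediate, and 97.7% ends as intermediate. Theta's target, as a share of target plus over-reaction product, is 0.377, against the keeping fraction of 0.344.

9. Theta's neighbour holds 0.96 M of starting material. If its target is also made at the start, the keeping fraction gives 0.344 as that share. The neighbour ends with 0.390% target and 0.672% over-reaction product, a share of 0.367.

Readings and results come from a simulation with constants of no real substance, and the scatter is random.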